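Ring A of the trans-decalin is disconnected at C3–C4 (drimane numbering), which unmasks a pinane made from (1S,5S)-verbenone in which C4 is still the CMe2 bridge of the cyclobutane C4–C5–C6–C7. The key step exploits the strained C4–C7 bond of this four-membered ring, held antiperiplanar to an ionizable C8–O bond: departure of the C8 oxygen breaks C4–C7, creates the Δ7 alkene of ring B and a cation at C4, and the tethered C2 silyl enol ether closes ring A through C3, all in one operation. Its precursor is a 2-pinanyl trimethylsilyl ether carrying the C10 methyl, the C9 silyloxymethyl arm and a C10 2-(trimethylsilyloxy)allyl chain.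

Key step: step 10

Conventions: drimane numbering is used for every compound; "syn" and "anti" refer to the CMe2 bridge (C4) of the pinane.
Assumption: (1S,5S)-(−)-verbenone of high enantiomeric purity is used; the route preserves its ee but does not raise it.
Design remark (correction at C8): the precursor is built as the C8 epimer with the silyloxy group anti to the bridge. Methyl addition to the C8 ketone would give the other epimer (oxygen syn), whose C8–O bond is antiperiplanar to C6–C7 and not to C4–C7, which invites a fenchyl-type shift. Steps 5–7 place the oxygen on the correct face.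

**Step 1**
Reactants: 1 (1S,5S)-(−)-verbenone; 2 allylmagnesium bromide
Product: 3 TMS enol ether of the 1,4-adduct (C8–OSiMe3 with C8=C9; C10 methyl syn and C10 allyl anti to the bridge)
Conditions: CuBr·SMe2 (1.2 equiv), TMSCl (2 equiv), THF, −78 → −40 °C; cold aq. NaHCO3
Reagents that add atoms: chlorotrimethylsilane, C[Si](C)(C)Cl
Why: Conjugate addition of an allylcopper reagent accelerated by TMSCl; the allyl group can reach C10 only from the face anti to the CMe2 bridge, whose syn methyl shields the other face, which sets C10 (methyl syn, chain anti) and traps the enolate as its silyl ether.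

**Step 2**
Reactants: 3 TMS enol ether
Product: 5 9-hydroxymethyl C8 ketone with the hydroxymethyl group anti to the bridge, via lithium enolate 4 (not isolated)
Conditions: MeLi, THF, 0 °C; CH2O (gas, from cracked paraformaldehyde), −78 °C; aq. NH4Cl
Reagents that add atoms: formaldehyde, C=O
Why: Regiospecific enolate generation from the silyl enol ether followed by aldol addition to formaldehyde; C9 is the only enolizable position because C7 is a bridgehead, the C9–C11 bond should form anti to the bridge, and this C9 configuration is provisional because step 4 resets it.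

**Step 3**
Reactants: 5 hydroxymethyl ketone
Product: 6 TBDPS ether of 5
Conditions: TBDPSCl, imidazole, DMF, 0 °C → rt
Reagents that add atoms: tert-butyl(chloro)diphenylsilane, CC(C)(C)[Si](Cl)(c1ccccc1)c1ccccc1
Why: Standard silylation of a primary alcohol; the bulky, acid-stable TBDPS group is chosen to survive the Lewis acid of step 10 and to keep the C11 oxygen from trapping the C4 cation.

**Step 4**
Reactants: 6 TBDPS ether
Product: 8 C8 ketone with the C9 silyloxymethyl arm syn to the bridge, via lithium enolate 7 (not isolated)
Conditions: LDA, THF, −78 → −40 °C; AcOH in THF, −78 °C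
Reagents that add atoms: none
Why: Enolate formation followed by kinetic C-protonation; the proton should be delivered to C9 on the face anti to the CMe2 bridge (the syn face carries the bridge methyl and the C10 methyl), so the silyloxymethyl arm ends syn to the bridge and cis to the C10 methyl, which is the C9 configuration of the target.

**Step 5**
Reactants: 8 ketone
Product: 9 8-methylene pinane (exocyclic C8=CH2)
Conditions: Cp2TiMe2, toluene, 70 °C, dark
Reagents that add atoms: dimethyltitanocene, C[Ti](C)(C1C=CC=C1)C1C=CC=C1
Why: Petasis methylenation; the non-basic titanium methylidene olefinates hindered, enolizable ketones without epimerizing the adjacent C9 center or eliminating the β-silyloxy group.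

**Step 6**
Reactants: 9 8-methylene pinane
Product: 10 bis-epoxide (C8 spiro-epoxide with oxygen anti to the bridge; side-chain epoxide as a mixture of C2 epimers)
Conditions: DMDO (excess), acetone/CH2Cl2, 0 °C → rt
Reagents that add atoms: dimethyldioxirane, CC1(C)OO1
Why: Dioxirane epoxidation under neutral conditions; the exocyclic C8 alkene should be attacked anti to the CMe2 bridge as in β-pinene, which fixes the C8 oxygen anti and the new CH2 syn to the bridge, and the side-chain alkene is epoxidized as well without consequence because its new center is removed in step 8.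

**Step 7**
Reactants: 10 bis-epoxide
Product: 11 diol (C8 tertiary alcohol with OH anti and methyl syn to the bridge; C2 secondary alcohol as an epimer mixture)
Conditions: LiEt3BH, THF, 0 °C → rt; H2O
Reagents that add atoms: none
Why: Hydride opening of both epoxides at their CH2 termini (SN2), which leaves the C8–O bond untouched (oxygen anti, new C8 methyl syn) and turns the side chain into the C2 carbinol.

**Step 8**
Reactants: 11 diol
Product: 12 hydroxy ketone (C8 tertiary alcohol; acetonyl chain on C10)
Conditions: TPAP (cat.), NMO, 4 Å MS, CH2Cl2, rt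
Reagents that add atoms: none
Why: Ley–Griffith oxidation; only the secondary C2 carbinol can be oxidized, and the neutral conditions spare the acid-labile tertiary pinanyl alcohol.

**Step 9**
Reactants: 12 hydroxy ketone
Product: 13 key precursor (C8–OSiMe3 anti to the bridge; terminal C2 trimethylsilyl enol ether C2=C3H2)
Conditions: TMSCl (excess), then LDA (2.5 equiv), THF, −78 → 0 °C; pentane, cold aq. NaHCO3
Reagents that add atoms: chlorotrimethylsilane, C[Si](C)(C)Cl
Why: Kinetic enolization with in situ silylation; LDA should remove a proton from the unhindered C3 methyl group in preference to the neopentyl C1 methylene to give the terminal silyl enol ether, and the C8 lithium alkoxide is silylated as the mixture warms.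

**Step 10**
Reactants: 13 key precursor
Product: 14 2-oxo-ent-drim-7-en-11-yl TBDPS ether (trans-fused; C9 arm equatorial and cis to the C10 methyl)
Conditions: TMSOTf (0.3 equiv), 2,6-di-tert-butyl-4-methylpyridine (0.4 equiv), CH2Cl2, −78 → −30 °C; aq. NaHCO3
Reagents that add atoms: none
Why: Proposed new method: TMSOTf silylates the C8 ether oxygen so that hexamethyldisiloxane departs, and because this C8–O bond is antiperiplanar to the strained C4–C7 bond, ionization and cyclobutane cleavage should merge into one Grob-type event that gives the Δ7 alkene of ring B and a tertiary cation at C4; the enol ether carbon C3 then attacks C4, and loss of the silyl group from the oxocarbenium ion leaves the C2 ketone and regenerates the promoter. The closest known reaction types are the acid-induced opening of 2-pinanyl cations to p-menth-1-en-8-yl cations (pinan-2-ol to α-terpineol) and the Lewis-acid tert-alkylation of silyl enol ethers by SN1-active electrophiles, which have not been run as one cascade. Ring A closes in the 6-endo mode with respect to the enol ether, both C2 and C3 ending in the ring (a 6-(enolendo) closure), through a chair transition state. No stereocenter is formed: C5 and C10 are in place, and since C4 on C5 and C1 on C10 are trans on ring B the fusion can only be trans. The step needs fragmentation to outrun Wagner–Meerwein shift, proton loss and capture at C8; this should be secured by the antiperiplanar nucleofuge (the C6–C7 bond that would lead to a fenchyl-type shift is gauche to it), the non-nucleophilic counter-ion, the hindered pyridine that removes adventitious acid, and the six-membered transition state open to the C4 cation.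

**Step 11**
Reactants: 14 ketone
Product: 15 Δ2 trimethylsilyl enol ether of 14 (C2=C3)
Conditions: TMSOTf, Et3N, CH2Cl2, 0 °C → rt
Reagents that add atoms: trimethylsilyl triflate, C[Si](C)(C)OS(=O)(=O)C(F)(F)F
Why: Silyl enol ether formation by soft enolization under equilibrating conditions; a trans-fused 2-decalone should enolize preferentially toward C3 (as 2-oxo-5α-steroids do), because a C1=C2 double bond next to the ring-fusion carbon is the more strained alternative.

**Step 12**
Reactants: 15 Δ2 silyl enol ether
Product: 18 equatorial ketol (3S)-3-hydroxy-2-oxo-ent-drim-7-en-11-yl TBDPS ether, via silyloxy epoxide 16 (not isolated), via axial ketol 17 (not isolated)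
Conditions: DMDO (1.05 equiv), acetone/CH2Cl2, −78 → −40 °C; then K2CO3 (cat.), MeOH, rt, argon
Reagents that add atoms: dimethyldioxirane, CC1(C)OO1
Why: Rubottom oxidation followed by base equilibration of the α-ketol; the dioxirane should attack the electron-rich enol ether (faster than the Δ7 alkene) anti to the axial C4 and C10 methyls, which gives the axial C3 alcohol after methanolysis, and enediol equilibration then sets C3 as the equatorial, hydrogen-bonded 3-hydroxy-2-ketone, expected to be the most stable ketol because its carbonyl stays 1,3 to both axial methyls.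

**Step 13**
Reactants: 18 equatorial ketol
Product: 19 (3S)-3,11-dihydroxy-ent-drim-7-en-2-one
Conditions: HF·pyridine, THF/pyridine, 0 °C → rt
Reagents that add atoms: none
Why: Fluoride-mediated desilylation under buffered acidic conditions, which cleaves the primary TBDPS ether without exposing the ketol to base.

**Step 14**
Reactants: 19 diol; 20 umbelliferone
Product: 21 (3S)-3-hydroxy-11-(2-oxo-2H-chromen-7-yloxy)-ent-drim-7-en-2-one
Conditions: PPh3, DIAD, THF, 0 °C → rt
Reagents that add atoms: none
Why: Mitsunobu etherification; the acidic 7-hydroxyl of the coumarin is alkylated by the activated primary C11 alcohol, the hindered secondary C3 hydroxyl next to the gem-dimethyl group should not be activated, and C11 is not a stereocenter.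

**Step 15**
Reactants: 21 hydroxy aryl ether; 22 angelic acid
Product: 24 target CNP0111364.1, via mixed anhydride 23 (not isolated)
Conditions: 2,4,6-trichlorobenzoyl chloride, Et3N, toluene, rt; then 21, 80 °C (no DMAP)
Reagents that add atoms: none
Why: Yamaguchi esterification through the mixed anhydride; O-acylation of the C3 hydroxyl proceeds with retention at C3, and the DMAP-free protocol is the one known to preserve the Z geometry of angelates.

**Compound list**
1 | (1S,5S)-(−)-verbenone | CC1=CC(=O)[C@H]2C[C@@H]1C2(C)C | starting material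
2 | allylmagnesium bromide | C=CC[Mg]Br | starting material
3 | TMS enol ether of the 1,4-adduct (C8–OSiMe3, C8=C9; C10 methyl syn, allyl anti to the bridge) | C=CC[C@@]1(C)C=C(O[Si](C)(C)C)[C@H]2C[C@@H]1C2(C)C | intermediate
4 | lithium enolate of the 1,4-adduct (not isolated) | C=CC[C@@]1(C)C=C([O-])[C@H]2C[C@@H]1C2(C)C.[Li+] | intermediate
5 | 9-hydroxymethyl C8 ketone, hydroxymethyl anti to the bridge | C=CC[C@@]1(C)[C@@H](CO)C(=O)[C@H]2C[C@@H]1C2(C)C | intermediate
6 | TBDPS ether of 5 | C=CC[C@@]1(C)[C@@H](CO[Si](c2ccccc2)(c3ccccc3)C(C)(C)C)C(=O)[C@H]4C[C@@H]1C4(C)C | intermediate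
7 | lithium C8 enolate of 6 (not isolated) | C=CC[C@@]1(C)C(CO[Si](c2ccccc2)(c3ccccc3)C(C)(C)C)=C([O-])[C@H]4C[C@@H]1C4(C)C.[Li+] | intermediate
8 | C8 ketone with the C9 silyloxymethyl arm syn to the bridge (cis to the C10 methyl) | C=CC[C@@]1(C)[C@H](CO[Si](c2ccccc2)(c3ccccc3)C(C)(C)C)C(=O)[C@H]4C[C@@H]1C4(C)C | intermediate
9 | 8-methylene pinane (C9 arm syn, C10 methyl syn, C10 allyl anti) | C=CC[C@@]1(C)[C@H](CO[Si](c2ccccc2)(c3ccccc3)C(C)(C)C)C(=C)[C@H]4C[C@@H]1C4(C)C | intermediate
10 | bis-epoxide (C8 spiro-epoxide, oxygen anti to the bridge; side-chain epoxide, C2 epimer mixture) | C1OC1C[C@@]2(C)[C@H](CO[Si](c3ccccc3)(c4ccccc4)C(C)(C)C)[C@]5(CO5)[C@H]6C[C@@H]2C6(C)C | intermediate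
11 | diol (C8 tertiary alcohol, OH anti and methyl syn to the bridge; C2 secondary alcohol, epimer mixture) | CC(O)C[C@@]1(C)[C@H](CO[Si](c2ccccc2)(c3ccccc3)C(C)(C)C)[C@@](C)(O)[C@H]4C[C@@H]1C4(C)C | intermediate
12 | hydroxy ketone (C8 tertiary alcohol; acetonyl chain on C10) | CC(=O)C[C@@]1(C)[C@H](CO[Si](c2ccccc2)(c3ccccc3)C(C)(C)C)[C@@](C)(O)[C@H]4C[C@@H]1C4(C)C | intermediate
13 | key precursor: pinane bis-silyl ether with C8–OSiMe3 anti to the bridge and the terminal C2 trimethylsilyl enol ether | C=C(O[Si](C)(C)C)C[C@@]1(C)[C@H](CO[Si](c2ccccc2)(c3ccccc3)C(C)(C)C)[C@@](C)(O[Si](C)(C)C)[C@H]4C[C@@H]1C4(C)C | intermediate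
14 | 2-oxo-ent-drim-7-en-11-yl TBDPS ether | O=C1C[C@@]2(C)[C@H](CO[Si](c3ccccc3)(c4ccccc4)C(C)(C)C)C(C)=CC[C@@H]2C(C)(C)C1 | intermediate
15 | Δ2 trimethylsilyl enol ether of 14 | C[Si](C)(C)OC1C[C@@]2(C)[C@H](CO[Si](c3ccccc3)(c4ccccc4)C(C)(C)C)C(C)=CC[C@@H]2C(C)(C)C=1 | intermediate
16 | 2-silyloxy 2,3-epoxide, oxygen anti to the axial C4 and C10 methyls (not isolated) | C[Si](C)(C)O[C@]12C[C@@]3(C)[C@H](CO[Si](c4ccccc4)(c5ccccc5)C(C)(C)C)C(C)=CC[C@@H]3C(C)(C)[C@H]1O2 | intermediate
17 | axial ketol: 3-hydroxy-2-ketone with OH trans to the C10 methyl (not isolated) | O[C@H]1C(=O)C[C@@]2(C)[C@H](CO[Si](c3ccccc3)(c4ccccc4)C(C)(C)C)C(C)=CC[C@@H]2C1(C)C | intermediate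
18 | equatorial ketol: (3S)-3-hydroxy-2-oxo-ent-drim-7-en-11-yl TBDPS ether (OH cis to the C10 methyl) | O[C@@H]1C(=O)C[C@@]2(C)[C@H](CO[Si](c3ccccc3)(c4ccccc4)C(C)(C)C)C(C)=CC[C@@H]2C1(C)C | intermediate
19 | (3S)-3,11-dihydroxy-ent-drim-7-en-2-one | O[C@@H]1C(=O)C[C@@]2(C)[C@H](CO)C(C)=CC[C@@H]2C1(C)C | intermediate
20 | umbelliferone (7-hydroxycoumarin) | O=c1ccc2ccc(O)cc2o1 | starting material
21 | (3S)-3-hydroxy-11-(2-oxo-2H-chromen-7-yloxy)-ent-drim-7-en-2-one | O[C@@H]1C(=O)C[C@@]2(C)[C@H](COc3ccc4ccc(=O)oc4c3)C(C)=CC[C@@H]2C1(C)C | intermediate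
22 | angelic acid ((Z)-2-methylbut-2-enoic acid) | C/C=C(/C)C(=O)O | starting material
23 | angelic 2,4,6-trichlorobenzoic mixed anhydride (not isolated) | C/C=C(/C)C(=O)OC(=O)c1c(Cl)cc(Cl)cc1Cl | intermediate
24 | CNP0111364.1: (3S,5S,9R,10R)-2-oxo-11-(2-oxo-2H-chromen-7-yloxy)-ent-drim-7-en-3-yl (Z)-2-methylbut-2-enoate | C/C=C(/C)C(=O)O[C@@H]1C(=O)C[C@@]2(C)[C@H](COc3ccc4ccc(=O)oc4c3)C(C)=CC[C@@H]2C1(C)C | target

**Step count and risks**
Total step count: 15. Longest linear sequence: 15 steps (1 → 24); umbelliferone and angelic acid enter as purchased materials in steps 14 and 15.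

The three steps most likely to fail:

1. Step 10 (Proposed new method). The enol ether may be desilylated before the C8 ether ionizes, or Wagner–Meerwein shift and proton loss from the cations may compete with ring closure. The fallback uses known reaction types and separates the two events; it sets out from hydroxy ketone 12. Dilute aqueous H2SO4 in acetone (the pinan-2-ol to α-terpineol ring opening) would give the monocyclic tertiary alcohol F1. HCl in ether at −20 °C would give the tertiary chloride F2. LDA and TMSCl at −78 °C would give the terminal silyl enol ether F3. TiCl4 in CH2Cl2 at −78 °C (intramolecular tert-alkylation of a silyl enol ether by an SN1-active chloride) would then close ring A and return to ketone 14.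

2. Step 11. Enolization toward C1 may compete with enolization toward C3, so that oxygen would enter on the wrong side of the ketone. The fallback installs the C3 oxygen before ring closure, where only the methyl group can enolize; it sets out from precursor 13. DMDO at −78 °C followed by warming (Rubottom oxidation with silyl migration) would give the 3-trimethylsilyloxy ketone F4. TMSOTf and Et3N would enolize it toward the oxygenated carbon to the (Z)-enediol bis-silyl ether F5. The ring closure of step 10 would then give the 3-silyloxy ketone F6 directly, with the oxygen expected equatorial because the Z enol ether holds it cis to the C2 oxygen in the chair transition state. K2CO3 in methanol would return to ketol 18.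

3. Step 12. Epimerization at C3 may stay incomplete, or the base may cause ketol transposition or autoxidation. The fallback sets C3 by hydride delivery instead of equilibration; it sets out from the axial ketol 17, which is isolated when the carbonate treatment is replaced by brief neutral methanolysis. Dess–Martin oxidation would give the diosphenol F7 (the 2,3-dione can enolize only toward C1). TBSCl and imidazole would give the enol silyl ether F8. NaBH4/CeCl3 (Luche reduction, hydride anti to the axial C4 and C10 methyls) would give the equatorial allylic alcohol F9. HF·pyridine would remove both silyl groups, the enol tautomerizing to the C2 ketone, and return to diol 19.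

**Further compounds**
F1 | step 10 | ring-opened tertiary alcohol (cyclohex-7-ene with 2-hydroxyprop-2-yl on C5, acetonyl and methyl on C10, TBDPSOCH2 on C9) | CC(=O)C[C@@]1(C)[C@H](CO[Si](c2ccccc2)(c3ccccc3)C(C)(C)C)C(C)=CC[C@@H]1C(C)(C)O
F2 | step 10 | tertiary chloride corresponding to F1 | CC(=O)C[C@@]1(C)[C@H](CO[Si](c2ccccc2)(c3ccccc3)C(C)(C)C)C(C)=CC[C@@H]1C(C)(C)Cl
F3 | step 10 | terminal trimethylsilyl enol ether of F2 | C=C(O[Si](C)(C)C)C[C@@]1(C)[C@H](CO[Si](c2ccccc2)(c3ccccc3)C(C)(C)C)C(C)=CC[C@@H]1C(C)(C)Cl
F4 | step 11 | 3-trimethylsilyloxy C2 ketone of the pinane series (C8–OSiMe3 retained) | C[Si](C)(C)OCC(=O)C[C@@]1(C)[C@H](CO[Si](c2ccccc2)(c3ccccc3)C(C)(C)C)[C@@](C)(O[Si](C)(C)C)[C@H]4C[C@@H]1C4(C)C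
F5 | step 11 | (Z)-2,3-bis(trimethylsilyloxy) enol ether of the pinane series | C[Si](C)(C)O/C=C(\O[Si](C)(C)C)C[C@@]1(C)[C@H](CO[Si](c2ccccc2)(c3ccccc3)C(C)(C)C)[C@@](C)(O[Si](C)(C)C)[C@H]4C[C@@H]1C4(C)C
F6 | step 11 | (3S)-3-trimethylsilyloxy-2-oxo-ent-drim-7-en-11-yl TBDPS ether | C[Si](C)(C)O[C@@H]1C(=O)C[C@@]2(C)[C@H](CO[Si](c3ccccc3)(c4ccccc4)C(C)(C)C)C(C)=CC[C@@H]2C1(C)C
F7 | step 12 | diosphenol: 2-hydroxy-3-oxo-ent-drima-1,7-dien-11-yl TBDPS ether | OC1=C[C@@]2(C)[C@H](CO[Si](c3ccccc3)(c4ccccc4)C(C)(C)C)C(C)=CC[C@@H]2C(C)(C)C1=O
F8 | step 12 | 2-O-TBS ether of F7 | CC(C)(C)[Si](C)(C)OC1=C[C@@]2(C)[C@H](CO[Si](c3ccccc3)(c4ccccc4)C(C)(C)C)C(C)=CC[C@@H]2C(C)(C)C1=O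
F9 | step 12 | (3S)-3-hydroxy-2-(TBS-oxy)-ent-drima-1,7-dien-11-yl TBDPS ether | CC(C)(C)[Si](C)(C)OC1=C[C@@]2(C)[C@H](CO[Si](c3ccccc3)(c4ccccc4)C(C)(C)C)C(C)=CC[C@@H]2C(C)(C)[C@@H]1O
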